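**Plan**

- Retrosynthesis: (1) cut the C11 O–acetyl bond (late TBS-to-acetyl exchange); (2) cut the C1–C2 bond of the 13-membered lactone, leaving C1 on O15 as a 2-pyridyl carbonate and C2 as a primary iodide; (3) cut C7–C8 and C12–C13 (three-component coupling on a cyclopentenone).
- Forward: the five-membered ring is bought as the enone; the ω-chain (C13–C20) and a C1-nor α-chain (C2–C7) are joined to it in one pot; C1 is then attached to O15 and the macrolactone ring is closed last at C1–C2 by a nickel-catalysed reductive coupling; TBS is finally exchanged for acetyl.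
- Enabling feature: the trans-vicinal chains on C8 and C12 of the cyclopentanone, with the E-C13=C14 and Z-C5=C6 alkenes, fold the seco compound into a hairpin that holds O15 (and so C1) over C2; C1 serves as a one-carbon stitch between O15 and C2, so no seco acid is needed.
- Stereochemistry: C15 from (S)-oct-1-yn-3-ol; C11 from (R)-4-silyloxycyclopentenone; C12 and C8 by anti conjugate addition and anti enolate alkylation; Z alkene from Lindlar reduction, E alkene from syn-hydrozirconation.

Key step: step 9

Assumption: enantiopure 6 and 10 and di(2-pyridyl) carbonate are purchased; C11 is kept as its TBS ether until after ring closure because the β-acetoxy ketone of the target is prone to elimination.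

**Route**

Step 1
Reactants: 1 pent-4-yn-1-ol
Product: 3 hex-2-yne-1,6-diol, via dilithium acetylide alkoxide 2 (not isolated)
Conditions: n-BuLi (2.1 equiv), THF–DMPU, −78 → 0 °C; (CH2O)n, 0 °C → rt; H2O
Reagents that add atoms: formaldehyde (as paraformaldehyde), C=O
Why: Acetylide hydroxymethylation, in which the O,C-dianion reacts with formaldehyde at the more nucleophilic acetylide carbon and adds the future C7; no stereocentre is formed.

Step 2
Reactants: 3 hex-2-yne-1,6-diol
Product: 4 (Z)-hex-2-ene-1,6-diol
Conditions: H2 (1 atm), Pd/CaCO3–Pb(OAc)2 (Lindlar catalyst), quinoline, MeOH, rt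
Reagents that add atoms: none
Why: Lindlar semihydrogenation delivers hydrogen syn on the poisoned palladium surface and should set the Z geometry of the future C5=C6 bond without over-reduction.

Step 3
Reactants: 4 (Z)-hex-2-ene-1,6-diol
Product: 5 (Z)-1,6-diiodohex-2-ene
Conditions: PPh3, I2, imidazole, CH2Cl2, 0 °C, dark; used at once
Reagents that add atoms: iodine, II
Why: Appel-type iodination converts both primary hydroxyls to iodides by SN2 displacement of alkoxyphosphonium ions, and the cold, dark conditions should preserve the Z alkene.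

Step 4
Reactants: 6 (S)-oct-1-yn-3-ol
Product: 7 (S)-triethyl(oct-1-yn-3-yloxy)silane
Conditions: TESCl, imidazole, CH2Cl2, 0 °C → rt
Reagents that add atoms: chlorotriethylsilane, CC[Si](Cl)(CC)CC
Why: Standard silylation of the secondary propargylic alcohol, with TES chosen so that it can later be removed beside the C11 TBS ether; the future C15 stereocentre is not touched.

Step 5
Reactants: 7 (S)-triethyl(oct-1-yn-3-yloxy)silane
Product: 9 (S,E)-triethyl[(1-iodooct-1-en-3-yl)oxy]silane, via alkenylzirconocene chloride 8 (not isolated)
Conditions: Cp2Zr(H)Cl, THF, rt; then I2, 0 °C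
Reagents that add atoms: iodine, II
Why: Schwartz hydrozirconation adds Zr–H syn with zirconium at the terminal carbon and iodinolysis proceeds with retention, which should give the E-vinyl iodide (future C13=C14).

Step 6
Reactants: 9 (S,E)-triethyl[(1-iodooct-1-en-3-yl)oxy]silane; 10 (R)-4-[(tert-butyldimethylsilyl)oxy]cyclopent-2-en-1-one; 5 (Z)-1,6-diiodohex-2-ene
Product: 14 (2R,3R,4R)-4-[(tert-butyldimethylsilyl)oxy]-2-[(Z)-6-iodohex-2-en-1-yl]-3-[(S,E)-3-[(triethylsilyl)oxy]oct-1-en-1-yl]cyclopentan-1-one, via vinyllithium 11 (not isolated), via lithium alkenyldimethylzincate 12 (not isolated), via zinc enolate 13 (not isolated)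
Conditions: t-BuLi (2 equiv), Et2O, −78 °C; ZnMe2, THF, −78 → 0 °C; 10, THF, −78 °C; HMPA, 5 (3 equiv), −78 → −40 °C; aq. NH4Cl
Reagents that add atoms: none
Why: Three-component conjugate addition–enolate alkylation (organozincate variant), in which the alkenyl group adds anti to the C11 silyloxy group to set C12 and the zinc enolate is alkylated at the allylic iodide terminus of 5 anti to the new C12 substituent to set C8 (all-trans ring), the primary iodide terminus being far less reactive.

Step 7
Reactants: 14 (the bis-silyl ether from step 6)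
Product: 15 (2R,3R,4R)-4-[(tert-butyldimethylsilyl)oxy]-3-[(S,E)-3-hydroxyoct-1-en-1-yl]-2-[(Z)-6-iodohex-2-en-1-yl]cyclopentan-1-one
Conditions: AcOH–THF–H2O (3:1:1), rt
Reagents that add atoms: none
Why: Chemoselective acidic solvolysis, since the secondary allylic TES ether is cleaved much faster than the more hindered TBS ether and the mildly acidic medium should not eliminate the β-silyloxy ketone.

Step 8
Reactants: 15 (the C15 alcohol)
Product: 16 (S,E)-1-[(1R,2R,5R)-5-[(tert-butyldimethylsilyl)oxy]-2-[(Z)-6-iodohex-2-en-1-yl]-3-oxocyclopentyl]oct-1-en-3-yl pyridin-2-yl carbonate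
Conditions: di(2-pyridyl) carbonate, i-Pr2NEt, DMAP (cat.), CH2Cl2, rt
Reagents that add atoms: di(pyridin-2-yl) carbonate, O=C(Oc1ccccn1)Oc1ccccn1
Why: Acylation of the C15 alcohol to a mixed activated carbonate attaches C1 to O15 with retention at C15, and the hindered base should not quaternise the primary iodide.

Step 9
Reactants: 16 (the 2-pyridyl carbonate with the C2 iodide)
Product: 17 11-O-(tert-butyldimethylsilyl)prostaglandin E2 1,15-lactone
Conditions: NiBr2(dme) (30 mol %), 4,4'-di-tert-butyl-2,2'-bipyridine (33 mol %), Zn dust (4 equiv), DMA, 25 °C, 16 added by syringe pump over 12 h (final 2 mM)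
Reagents that add atoms: none
Why: Proposed new method: zerovalent nickel (dtbbpy) should insert into the acyl C–O bond of the 2-pyridyl carbonate (N,O-chelation by the pyridyl group) to give an alkoxycarbonylnickel pyridonate, while a monovalent nickel species abstracts iodine from C2; the primary C2 radical is captured by the alkoxycarbonylnickel centre of the same molecule and reductive elimination from trivalent nickel forms C1–C2, zinc returning nickel to its low-valent state. The closest known reaction types are the nickel-catalysed, zinc-mediated reductive cross-electrophile couplings of alkyl iodides with 2-pyridyl carboxylates or S-(2-pyridyl) thioesters (ketones) and of alkyl halides with chloroformates (esters), all intermolecular; the carbonate electrophile and the macrocyclic mode are the untested elements. The 13-membered lactone ring is closed by intramolecular C(sp3)–C(acyl) reductive elimination at nickel, not by radical attack on a π bond, and the ring strain is low because the trans-vicinal chains on C8 and C12 of the cyclopentanone together with the E-C13=C14 and Z-C5=C6 alkenes already hold O15–C1 over C2. No stereocentre is formed, and C8, C11, C12 and C15 are not touched by the neutral, room-temperature medium. The step needs insertion at the acyl C–O(pyridyl) bond in preference to ionisation of the allylic C15–O bond, which the chelating leaving group and the hindered, 1,3-dialkylated allyl unit should secure, and ring closure in preference to oligomerisation or hydrodehalogenation, which syringe-pump addition to 2 mM and the dry medium should secure. The C2 radical has no 5-exo or 6-exo pathway onto C5=C6 (only 4-exo or 5-endo), so it should persist until it is captured.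

Step 10
Reactants: 17 11-O-(tert-butyldimethylsilyl)prostaglandin E2 1,15-lactone
Product: 18 prostaglandin E2 1,15-lactone
Conditions: HF·pyridine, MeCN, 0 °C
Reagents that add atoms: none
Why: Fluoride-mediated desilylation under mildly acidic conditions should free the C11 hydroxyl without β-elimination or cleavage of the allylic lactone.

Step 11
Reactants: 18 prostaglandin E2 1,15-lactone
Product: 19 prostaglandin E2 1,15-lactone 11-acetate (target)
Conditions: Ac2O, pyridine, 0 °C, 2 h; cold neutral work-up
Reagents that add atoms: acetic anhydride, CC(=O)OC(C)=O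
Why: Pyridine-mediated acetylation (nucleophilic acyl substitution) of the secondary C11 alcohol proceeds with retention, and low temperature with short contact should limit E1cB loss of acetic acid from the β-acetoxy ketone.

**Compound list**

1 | pent-4-yn-1-ol | C#CCCCO | starting material
2 | O,C-dilithiated pent-4-yn-1-ol (dilithium acetylide alkoxide) | [Li]C#CCCCO[Li] | intermediate
3 | hex-2-yne-1,6-diol | OCC#CCCCO | intermediate
4 | (Z)-hex-2-ene-1,6-diol | OC/C=C\CCCO | intermediate
5 | (Z)-1,6-diiodohex-2-ene | IC/C=C\CCCI | intermediate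
6 | (S)-oct-1-yn-3-ol | CCCCC[C@H](O)C#C | starting material
7 | (S)-triethyl(oct-1-yn-3-yloxy)silane | CCCCC[C@H](O[Si](CC)(CC)CC)C#C | intermediate
8 | chloro[(S,E)-3-(triethylsilyloxy)oct-1-en-1-yl]zirconocene | CCCCC[C@H](O[Si](CC)(CC)CC)/C=C/[Zr](Cl)(C1C=CC=C1)C1C=CC=C1 | intermediate
9 | (S,E)-triethyl[(1-iodooct-1-en-3-yl)oxy]silane | CCCCC[C@H](O[Si](CC)(CC)CC)/C=C/I | intermediate
10 | (R)-4-[(tert-butyldimethylsilyl)oxy]cyclopent-2-en-1-one | O=C1C=C[C@H](O[Si](C)(C)C(C)(C)C)C1 | starting material
11 | [(S,E)-3-(triethylsilyloxy)oct-1-en-1-yl]lithium | CCCCC[C@H](O[Si](CC)(CC)CC)/C=C/[Li] | intermediate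
12 | lithium dimethyl[(S,E)-3-(triethylsilyloxy)oct-1-en-1-yl]zincate | CCCCC[C@H](O[Si](CC)(CC)CC)/C=C/[Zn-](C)C.[Li+] | intermediate
13 | lithium dimethylzincate enolate of (3R,4R)-4-(TBS-oxy)-3-[(S,E)-3-(TES-oxy)oct-1-enyl]cyclopentanone (C8=C9 enolate) | CCCCC[C@H](O[Si](CC)(CC)CC)/C=C/[C@H]1[C@H](O[Si](C)(C)C(C)(C)C)CC(O[Zn-](C)C)=C1.[Li+] | intermediate
14 | (2R,3R,4R)-4-[(tert-butyldimethylsilyl)oxy]-2-[(Z)-6-iodohex-2-en-1-yl]-3-[(S,E)-3-[(triethylsilyl)oxy]oct-1-en-1-yl]cyclopentan-1-one | CCCCC[C@H](O[Si](CC)(CC)CC)/C=C/[C@H]1[C@H](O[Si](C)(C)C(C)(C)C)CC(=O)[C@@H]1C/C=C\CCCI | intermediate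
15 | (2R,3R,4R)-4-[(tert-butyldimethylsilyl)oxy]-3-[(S,E)-3-hydroxyoct-1-en-1-yl]-2-[(Z)-6-iodohex-2-en-1-yl]cyclopentan-1-one | CCCCC[C@H](O)/C=C/[C@H]1[C@H](O[Si](C)(C)C(C)(C)C)CC(=O)[C@@H]1C/C=C\CCCI | intermediate
16 | (S,E)-1-[(1R,2R,5R)-5-[(tert-butyldimethylsilyl)oxy]-2-[(Z)-6-iodohex-2-en-1-yl]-3-oxocyclopentyl]oct-1-en-3-yl pyridin-2-yl carbonate | CCCCC[C@H](OC(=O)Oc1ccccn1)/C=C/[C@H]1[C@H](O[Si](C)(C)C(C)(C)C)CC(=O)[C@@H]1C/C=C\CCCI | intermediate
17 | 11-O-(tert-butyldimethylsilyl)prostaglandin E2 1,15-lactone | CCCCC[C@H]1/C=C/[C@H]2[C@H](O[Si](C)(C)C(C)(C)C)CC(=O)[C@@H]2C/C=C\CCCC(=O)O1 | intermediate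
18 | prostaglandin E2 1,15-lactone | CCCCC[C@H]1/C=C/[C@H]2[C@H](O)CC(=O)[C@@H]2C/C=C\CCCC(=O)O1 | intermediate
19 | prostaglandin E2 1,15-lactone 11-acetate (CNP0241847.1) | CCCCC[C@H]1/C=C/[C@H]2[C@H](OC(C)=O)CC(=O)[C@@H]2C/C=C\CCCC(=O)O1 | target

**Step count**

Total: 11 steps. Longest linear sequence: 9 steps (1, 2, 3, 6, 7, 8, 9, 10, 11).

**Steps most likely to fail**

Step 9 (the proposed ring closure). The likely failures are ionisation of the allylic C15–O bond at low-valent nickel, slow insertion into the carbonate C–O bond, and hydrodehalogenation or oligomerisation outrunning ring closure. The fallback closes the ring at the C1–O15 bond by known chemistry; it sets out from 15 and comes back at 17. Iodo alcohol 15 would be carboxylated at C2 with CO2 under nickel-catalysed reductive conditions (NiCl2(dme), 2,9-dimethyl-1,10-phenanthroline, Mn powder, DMF, CO2 1 atm, rt) to give the seco acid 11-O-(tert-butyldimethylsilyl)prostaglandin E2 F1. Treatment with 2,2'-dipyridyl disulfide and PPh3 would give its S-(2-pyridyl) thioester F2, which on heating in xylene at high dilution (Corey–Nicolaou macrolactonisation) should cyclise onto the C15 hydroxyl and rejoin the route at 17.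

Step 6 (three-component coupling). The likely failures are loss of Z geometry in the allylic iodide before alkylation, and slow alkylation of the zinc enolate that allows proton transfer and β-elimination of the C11 silyloxy group. The fallback sets out from 3 (with 9 and 10) and comes back at 14. Diol 3 would be converted with PPh3, I2 and imidazole into 1,6-diiodohex-2-yne F3, a more reactive propargylic electrophile with no alkene geometry to lose. Used in place of 5 in the same one-pot conjugate addition–alkylation, it should give the 5,6-didehydro ketone F4 (C5≡C6 alkyne analogue of 14). Lindlar semihydrogenation (H2, Pd/CaCO3–Pb(OAc)2, quinoline) would then install the Z alkene at the late stage and return to 14.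

Step 11 (acetylation). The likely failure is E1cB elimination of acetic acid from the β-acetoxy ketone under the basic acylation or during purification, giving the cyclopentenone. The fallback sets out from 18 and comes back at 19. It replaces base-mediated anhydride acylation by neutral enzymatic transesterification: immobilised Candida antarctica lipase B with vinyl acetate in dry toluene at rt, with no amine present. No new compound arises (F0).

**Further compounds**

F1 | step 9 | 11-O-(tert-butyldimethylsilyl)prostaglandin E2 (seco acid) | CCCCC[C@H](O)/C=C/[C@H]1[C@H](O[Si](C)(C)C(C)(C)C)CC(=O)[C@@H]1C/C=C\CCCC(=O)O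
F2 | step 9 | S-(pyridin-2-yl) thioester of F1 | CCCCC[C@H](O)/C=C/[C@H]1[C@H](O[Si](C)(C)C(C)(C)C)CC(=O)[C@@H]1C/C=C\CCCC(=O)Sc1ccccn1
F3 | step 6 | 1,6-diiodohex-2-yne | ICC#CCCCI
F4 | step 6 | (2R,3R,4R)-4-[(tert-butyldimethylsilyl)oxy]-2-(6-iodohex-2-yn-1-yl)-3-[(S,E)-3-[(triethylsilyl)oxy]oct-1-en-1-yl]cyclopentan-1-one | CCCCC[C@H](O[Si](CC)(CC)CC)/C=C/[C@H]1[C@H](O[Si](C)(C)C(C)(C)C)CC(=O)[C@@H]1CC#CCCCI
F0 | step 11 | none | none
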